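**Assumptions**
- The target has no stereocentre and is achiral, so "single enantiomer" needs no control; the only stereo-element in the route is an E-alkene that is hydrogenated away.
- In steps 2, 4 and 5 the same operation runs two or three times in one flask; the singly reacted species are mixtures of positional isomers and are not numbered separately.

**Retrosynthetic overview**
1. Target 10 ⇐ global hydrogenation of tris(benzyl ether) stilbene 8 (C=C saturation plus three O-debenzylations).
2. 8 ⇐ twofold sp2–sp3 Negishi coupling of dibromostilbene 5 with benzylic zinc reagent 7 (from chloride 6); this forms both diarylmethane C–C bonds.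
3. 5 ⇐ Horner–Wadsworth–Emmons olefination of dibromo aldehyde 3 with phosphonate 4 (the two-carbon bridge).
4. 3 ⇐ twofold ring bromination of 2 ⇐ O-benzylation of 1; the OH/OMe differentiation is bought with 1.
5. No ring is formed: all four benzene rings come from commercial 1, 4 and 6.

**Route**

Step 1
Reactants: 1 3-hydroxy-5-methoxybenzaldehyde
Product: 2 3-(benzyloxy)-5-methoxybenzaldehyde
Conditions: BnBr (1.1 eq), K2CO3 (1.5 eq), DMF, rt
Reagents that add atoms: benzyl bromide, BrCc1ccccc1
Why: Williamson ether synthesis on the only acidic OH; benzyl is chosen so that all three phenol protections fall together in the final hydrogenolysis, and no stereocentre is formed.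

Step 2
Reactants: 2 3-(benzyloxy)-5-methoxybenzaldehyde
Product: 3 3-(benzyloxy)-2,6-dibromo-5-methoxybenzaldehyde
Conditions: NBS (2.2 eq), DMF, 0 °C → 50 °C, dark
Reagents that add atoms: N-bromosuccinimide, O=C1CCC(=O)N1Br
Why: Twofold electrophilic aromatic bromination; C2 and C6 are each para to one alkoxy group and ortho to the other, whereas C4 is crowded between two alkoxy groups and is the slow site in 3,5-dialkoxyaryl systems, and no stereocentre is formed.

Step 3
Reactants: 3 3-(benzyloxy)-2,6-dibromo-5-methoxybenzaldehyde; 4 diethyl benzylphosphonate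
Product: 5 (E)-1-(benzyloxy)-2,4-dibromo-5-methoxy-3-(2-phenylethenyl)benzene
Conditions: KOtBu (1.3 eq), THF, 0 °C → rt
Reagents that add atoms: none
Why: Horner–Wadsworth–Emmons olefination of a non-enolisable aldehyde gives the thermodynamic E-stilbene; the geometry is of no consequence because the alkene is hydrogenated in step 5, and no stereocentre is formed.

Step 4
Reactants: 5 (E)-1-(benzyloxy)-2,4-dibromo-5-methoxy-3-(2-phenylethenyl)benzene; 6 4-(benzyloxy)benzyl chloride
Product: 8 (E)-1-(benzyloxy)-2,4-bis[4-(benzyloxy)benzyl]-5-methoxy-3-(2-phenylethenyl)benzene, via 4-(benzyloxy)benzylzinc chloride 7 (not isolated)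
Conditions: 6 (3 eq), Zn dust, LiCl, THF, rt; then 5, Pd(OAc)2 (5 mol %), SPhos (10 mol %), THF, 60 °C
Reagents that add atoms: none
Why: Twofold Negishi cross-coupling; the benzylic zinc reagent has no β-hydrogen and transmetalates fast, Pd/SPhos handles di-ortho-substituted electron-rich aryl bromides, the benzyl ethers and the alkene are tolerated, and no stereocentre is formed.

Step 5
Reactants: 8 (E)-1-(benzyloxy)-2,4-bis[4-(benzyloxy)benzyl]-5-methoxy-3-(2-phenylethenyl)benzene
Product: 10 2,4-bis(4-hydroxybenzyl)-5-methoxy-3-(2-phenylethyl)phenol, via 1-(benzyloxy)-2,4-bis[4-(benzyloxy)benzyl]-5-methoxy-3-(2-phenylethyl)benzene 9 (not isolated)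
Conditions: H2 (1–3 atm), 10% Pd/C, THF–MeOH, rt
Reagents that add atoms: none
Why: Heterogeneous catalytic hydrogenation saturates the stilbene C=C first and then hydrogenolyses the three aryl benzyl ethers, while the aryl methyl ether and the diarylmethane C–C bonds are inert; the product is achiral.

**Compound list**
1 | 3-hydroxy-5-methoxybenzaldehyde | COc1cc(O)cc(C=O)c1 | starting material
2 | 3-(benzyloxy)-5-methoxybenzaldehyde | COc1cc(OCc2ccccc2)cc(C=O)c1 | intermediate
3 | 3-(benzyloxy)-2,6-dibromo-5-methoxybenzaldehyde | COc1cc(OCc2ccccc2)c(Br)c(C=O)c1Br | intermediate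
4 | diethyl benzylphosphonate | CCOP(=O)(Cc1ccccc1)OCC | starting material
5 | (E)-1-(benzyloxy)-2,4-dibromo-5-methoxy-3-(2-phenylethenyl)benzene | COc1cc(OCc2ccccc2)c(Br)c(/C=C/c2ccccc2)c1Br | intermediate
6 | 4-(benzyloxy)benzyl chloride | ClCc1ccc(OCc2ccccc2)cc1 | starting material
7 | 4-(benzyloxy)benzylzinc chloride | Cl[Zn]Cc1ccc(OCc2ccccc2)cc1 | intermediate (not isolated)
8 | (E)-1-(benzyloxy)-2,4-bis[4-(benzyloxy)benzyl]-5-methoxy-3-(2-phenylethenyl)benzene | COc1cc(OCc2ccccc2)c(Cc2ccc(OCc3ccccc3)cc2)c(/C=C/c2ccccc2)c1Cc1ccc(OCc2ccccc2)cc1 | intermediate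
9 | 1-(benzyloxy)-2,4-bis[4-(benzyloxy)benzyl]-5-methoxy-3-(2-phenylethyl)benzene | COc1cc(OCc2ccccc2)c(Cc2ccc(OCc3ccccc3)cc2)c(CCc2ccccc2)c1Cc1ccc(OCc2ccccc2)cc1 | intermediate (not isolated)
10 | 2,4-bis(4-hydroxybenzyl)-5-methoxy-3-(2-phenylethyl)phenol (IN1158) | COc1cc(O)c(Cc2ccc(O)cc2)c(CCc2ccccc2)c1Cc1ccc(O)cc1 | target

**Totals**
Total step count: 5. Longest linear sequence: 5 steps (1 → 2 → 3 → 5 → 8 → 10); the zinc reagent 7 is made in the flask within step 4.

**Three steps most likely to fail, with fallbacks**

Step 4 (most at risk). Both C–Br bonds are flanked by two ortho substituents on an electron-rich ring, so the coupling may stall at the mono-benzylated stage or give protodebromination. The fallback sets out from 5 and comes back to the route at 10, and replaces cross-coupling by carbonyl addition. Two successive bromine–lithium exchanges on 5 (n-BuLi, THF, −78 °C), each quenched in the same pot with 4-(benzyloxy)benzaldehyde, give the bis(diarylcarbinol) (E)-[4-(benzyloxy)-6-methoxy-2-(2-phenylethenyl)-1,3-phenylene]bis{[4-(benzyloxy)phenyl]methanol} F1 as a diastereomer mixture. Hydrogenation of F1 over Pd/C in EtOAc–MeOH with a little HCl saturates the alkene, removes the three benzyl ethers and hydrogenolyses the two electron-rich doubly benzylic C–OH bonds, giving 10 directly.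

Step 2. The second bromination has to enter a ring already deactivated by the formyl group and one bromine, so it may stop at the monobromide or give some C4 product. The fallback sets out from 2 and comes back to the route at 9, and moves the bromination to a more electron-rich ring that no longer carries the aldehyde. Olefination of 2 with 4 (KOtBu, THF) gives (E)-1-(benzyloxy)-3-methoxy-5-(2-phenylethenyl)benzene F2. Alkene-selective homogeneous hydrogenation (H2, RhCl(PPh3)3, benzene–EtOH), which leaves the benzyl ether intact, gives 1-(benzyloxy)-3-methoxy-5-(2-phenylethyl)benzene F3. NBS (2.1 eq, MeCN, 0 °C → rt) then brominates both positions ortho to the side chain and gives 1-(benzyloxy)-2,4-dibromo-5-methoxy-3-(2-phenylethyl)benzene F4. Negishi coupling of F4 with 7 under the step 4 conditions gives 9, here isolated, which is hydrogenolysed to 10 as in step 5.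

Step 3. The aldehyde sits between two ortho bromines, and the semi-stabilised phosphonate anion may add sluggishly. The fallback sets out from 3 and comes back to the route at 5, and builds the bridge by Grignard addition and elimination instead of olefination. Benzylmagnesium chloride (THF, −78 → 0 °C) adds to 3 to give racemic 1-[3-(benzyloxy)-2,6-dibromo-5-methoxyphenyl]-2-phenylethanol F5. Acid-catalysed dehydration (cat. TsOH, toluene, reflux, Dean–Stark) then gives the conjugated E-stilbene 5.

**Further compounds**
F1 | step 4 | (E)-[4-(benzyloxy)-6-methoxy-2-(2-phenylethenyl)-1,3-phenylene]bis{[4-(benzyloxy)phenyl]methanol} | COc1cc(OCc2ccccc2)c(C(O)c2ccc(OCc3ccccc3)cc2)c(/C=C/c2ccccc2)c1C(O)c1ccc(OCc2ccccc2)cc1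
F2 | step 2 | (E)-1-(benzyloxy)-3-methoxy-5-(2-phenylethenyl)benzene | COc1cc(OCc2ccccc2)cc(/C=C/c2ccccc2)c1
F3 | step 2 | 1-(benzyloxy)-3-methoxy-5-(2-phenylethyl)benzene | COc1cc(OCc2ccccc2)cc(CCc2ccccc2)c1
F4 | step 2 | 1-(benzyloxy)-2,4-dibromo-5-methoxy-3-(2-phenylethyl)benzene | COc1cc(OCc2ccccc2)c(Br)c(CCc2ccccc2)c1Br
F5 | step 3 | 1-[3-(benzyloxy)-2,6-dibromo-5-methoxyphenyl]-2-phenylethanol | COc1cc(OCc2ccccc2)c(Br)c(C(O)Cc2ccccc2)c1Br
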